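**Retrosynthetic overview**

1. Feature: in the 3,4-dihydro-2H-pyran ring (O1, C2, C3, C4, C5, C6) C2 carries the 4-hydroxy-3-methoxyphenyl ring, so O1–C2 is a p-hydroxybenzyl enol-ether bond that can be made, and reopened, through the p-quinone methide of that guaiacol ring.
2. Last disconnection O1–C2: oxidation of open-chain aldehyde 23 to its quinone methide and oxa-1,6-addition of the aldehyde enol oxygen; C2 is set from C3 (trans) and C5 becomes sp2.
3. 23 comes from the 1,1-disubstituted alkene 20 (hydroboration–oxidation, re-oxidation, PMB removal); 20 comes from Suzuki coupling of 2-bromoalkene 10 with benzofuran-2-ylboronate 19.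
4. C3 is set by Evans alkylation of the dihydroferulic acid imide 6 with 2,3-dibromopropene; 19 comes from 2',5'-dimethoxyacetophenone by iodination, demethylation, Sonogashira/5-endo-dig annulation, silylation and C2–H borylation.
5. Ring order: furan ring of the benzofuran (step 8), then the dihydropyran (step 15); both benzene rings are bought.

Key step: step 15

Remark: (R)-4-benzyl-2-oxazolidinone, 2,3-dibromopropene, 2',5'-dimethoxyacetophenone and (trimethylsilyl)acetylene are taken as purchased. The benzofuran phenol is carried as a TIPS ether. The aldehyde α-carbon and the two centres made in step 12 are carried as mixtures because each is destroyed before the end.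

**Route**

Step 1
Reactants: 1 dihydroferulic acid
Product: 3 3-[3-methoxy-4-(4-methoxybenzyloxy)phenyl]propanoic acid, via PMB ester 2 (not isolated)
Conditions: PMBCl (2.3 equiv), K2CO3, DMF, 60 °C; then 2 M NaOH, MeOH, 50 °C; HCl to pH 3
Reagents that add atoms: 4-methoxybenzyl chloride, COc1ccc(CCl)cc1; sodium hydroxide, [Na+].[OH-] (one carboxyl oxygen)
Why: Williamson O-alkylation of phenoxide and carboxylate followed by saponification leaves only the base-stable aryl PMB ether, which should mask the guaiacol through the enolate, hydride, borane and periodinane steps.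

Step 2
Reactants: 3 3-[3-methoxy-4-(4-methoxybenzyloxy)phenyl]propanoic acid; 4 (R)-4-benzyl-2-oxazolidinone
Product: 6 (R)-4-benzyl-3-{3-[3-methoxy-4-(4-methoxybenzyloxy)phenyl]propanoyl}oxazolidin-2-one, via mixed pivalic anhydride 5 (not isolated)
Conditions: PivCl, Et3N, THF, −20 °C; then 4, LiCl, −20 °C → rt
Reagents that add atoms: none
Why: Mixed-anhydride N-acylation of the oxazolidinone (LiCl/Et3N protocol) should occur at the less hindered carbonyl of the pivalic anhydride and install the Evans auxiliary.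

Step 3
Reactants: 6 (R)-4-benzyl-3-{3-[3-methoxy-4-(4-methoxybenzyloxy)phenyl]propanoyl}oxazolidin-2-one; 7 2,3-dibromopropene
Product: 8 (R)-4-benzyl-3-{(S)-4-bromo-2-[3-methoxy-4-(4-methoxybenzyloxy)benzyl]pent-4-enoyl}oxazolidin-2-one
Conditions: NaHMDS, THF, −78 °C; then 7 (3 equiv), −78 → −40 °C
Reagents that add atoms: none
Why: Evans asymmetric alkylation, in which the chelated (Z)-sodium enolate is attacked by the allylic bromide (SN2 at CH2Br, the vinylic bromide being inert) on the face opposite the C4 benzyl group, so the (R)-auxiliary should give the (S) α-centre that becomes C3 of the target.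

Step 4
Reactants: 8 (R)-4-benzyl-3-{(S)-4-bromo-2-[3-methoxy-4-(4-methoxybenzyloxy)benzyl]pent-4-enoyl}oxazolidin-2-one
Product: 9 (S)-4-bromo-2-[3-methoxy-4-(4-methoxybenzyloxy)benzyl]pent-4-en-1-ol
Conditions: LiBH4, MeOH (1 equiv), THF, 0 °C
Reagents that add atoms: none
Why: Reductive cleavage of the imide with LiBH4 should give the primary alcohol without touching the vinyl bromide or the PMB ether and without epimerising the new centre, and the auxiliary is recovered.

Step 5
Reactants: 9 (S)-4-bromo-2-[3-methoxy-4-(4-methoxybenzyloxy)benzyl]pent-4-en-1-ol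
Product: 10 (S)-4-bromo-2-[3-methoxy-4-(4-methoxybenzyloxy)benzyl]pent-4-en-1-yl acetate
Conditions: Ac2O, pyridine, DMAP (cat.), CH2Cl2, rt
Reagents that add atoms: acetic anhydride, CC(=O)OC(C)=O
Why: DMAP-catalysed acetylation installs the acetate of the target at the stage where it is the only hydroxyl.

Step 6
Reactants: 11 2',5'-dimethoxyacetophenone
Product: 12 1-(4-iodo-2,5-dimethoxyphenyl)ethanone
Conditions: NIS, TFA (cat.), MeCN, rt
Reagents that add atoms: N-iodosuccinimide, O=C1CCC(=O)N1I
Why: Electrophilic aromatic iodination should go ortho to the 5-methoxy group (the 2-methoxy group is cross-conjugated with the acetyl) and, of its two ortho sites, to the unhindered C4 para to the acetyl, as in the halogenation of 2,5-dimethoxybenzaldehyde.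

Step 7
Reactants: 12 1-(4-iodo-2,5-dimethoxyphenyl)ethanone
Product: 13 1-(2,5-dihydroxy-4-iodophenyl)ethanone
Conditions: BBr3 (3 equiv), CH2Cl2, −78 °C → rt; H2O
Reagents that add atoms: none
Why: BBr3 cleaves both aryl methyl ethers (Lewis acid-mediated SN2 demethylation) while aryl iodide and ketone survive, which frees the hydroxyl ortho to iodine for the annulation.

Step 8
Reactants: 13 1-(2,5-dihydroxy-4-iodophenyl)ethanone; 14 (trimethylsilyl)acetylene
Product: 17 1-(5-hydroxybenzofuran-6-yl)ethanone, via silylalkynyl phenol 15 (not isolated), via ethynyl phenol 16 (not isolated)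
Conditions: Pd(PPh3)2Cl2 (3 mol%), CuI (5 mol%), Et3N, THF, rt; then K2CO3, MeOH, 60 °C
Reagents that add atoms: none
Why: Sonogashira coupling at the aryl iodide, methanolysis of the C–Si bond and base/copper-promoted 5-endo-dig hydroalkoxylation of the o-ethynylphenol should give the benzofuran, because only the 5'-hydroxyl is ortho to the alkyne and the para-acetyl group polarises the alkyne for attack at its terminal carbon.

Step 9
Reactants: 17 1-(5-hydroxybenzofuran-6-yl)ethanone
Product: 18 1-[5-(triisopropylsilyloxy)benzofuran-6-yl]ethanone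
Conditions: TIPSCl, imidazole, DMAP (cat.), DMF, 40 °C
Reagents that add atoms: chlorotriisopropylsilane, CC(C)[Si](Cl)(C(C)C)C(C)C
Why: Silylation of the chelated phenol gives an aryl silyl ether that should withstand the aqueous base, borane, periodinane and acid of the later steps and is removed by fluoride at the end.

Step 10
Reactants: 18 1-[5-(triisopropylsilyloxy)benzofuran-6-yl]ethanone
Product: 19 1-[2-(4,4,5,5-tetramethyl-1,3,2-dioxaborolan-2-yl)-5-(triisopropylsilyloxy)benzofuran-6-yl]ethanone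
Conditions: B2pin2 (1.0 equiv), [Ir(OMe)(cod)]2 (1.5 mol%), dtbpy (3 mol%), THF, 60 °C
Reagents that add atoms: bis(pinacolato)diboron, CC1(C)OB(OC1(C)C)B1OC(C)(C)C(C)(C)O1
Why: Iridium-catalysed C–H borylation is selective for the benzofuran C2–H (α to oxygen and unhindered), the other ring C–H bonds being less acidic or flanked by substituents.

Step 11
Reactants: 10 (S)-4-bromo-2-[3-methoxy-4-(4-methoxybenzyloxy)benzyl]pent-4-en-1-yl acetate; 19 1-[2-(4,4,5,5-tetramethyl-1,3,2-dioxaborolan-2-yl)-5-(triisopropylsilyloxy)benzofuran-6-yl]ethanone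
Product: 20 (S)-4-[6-acetyl-5-(triisopropylsilyloxy)benzofuran-2-yl]-2-[3-methoxy-4-(4-methoxybenzyloxy)benzyl]pent-4-en-1-yl acetate
Conditions: XPhos Pd G3 (3 mol%), 0.5 M aq. K3PO4 (2 equiv), THF, 40 °C
Reagents that add atoms: none
Why: Suzuki–Miyaura coupling of the 2-bromoalkene with the heteroaryl boronate, in which a fast precatalyst at 40 °C with dilute phosphate should outrun protodeboronation and spare the acetate and the silyl ether.

Step 12
Reactants: 20 (S)-4-[6-acetyl-5-(triisopropylsilyloxy)benzofuran-2-yl]-2-[3-methoxy-4-(4-methoxybenzyloxy)benzyl]pent-4-en-1-yl acetate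
Product: 21 (2R)-5-hydroxy-4-[6-(1-hydroxyethyl)-5-(triisopropylsilyloxy)benzofuran-2-yl]-2-[3-methoxy-4-(4-methoxybenzyloxy)benzyl]pentyl acetate (mixture at C4 and at the carbinol carbon)
Conditions: 9-BBN (4 equiv), THF, 0 → 50 °C; then NaBO3·4H2O, THF/H2O, rt
Reagents that add atoms: sodium perborate, [Na+].[Na+].O[B-]1(O)OO[B-](O)(O)OO1 (oxygen of the primary alcohol)
Why: Anti-Markovnikov hydroboration of the 1,1-disubstituted alkene with 9-BBN and perborate oxidation should give the primary alcohol, while the excess borane also reduces the aryl ketone, which is intended because step 13 restores it (any ketone that survives converges there) and both new centres are destroyed later.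

Step 13
Reactants: 21 (2R)-5-hydroxy-4-[6-(1-hydroxyethyl)-5-(triisopropylsilyloxy)benzofuran-2-yl]-2-[3-methoxy-4-(4-methoxybenzyloxy)benzyl]pentyl acetate
Product: 22 (2R)-4-[6-acetyl-5-(triisopropylsilyloxy)benzofuran-2-yl]-2-[3-methoxy-4-(4-methoxybenzyloxy)benzyl]-5-oxopentyl acetate (C4 epimers)
Conditions: Dess–Martin periodinane (3 equiv), pyridine, CH2Cl2, 0 °C → rt
Reagents that add atoms: none
Why: Dess–Martin oxidation should convert the primary alcohol to the aldehyde and the benzylic carbinol back to the acetyl group under mild conditions that the PMB ether, the silyl ether and the acetate tolerate.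

Step 14
Reactants: 22 (2R)-4-[6-acetyl-5-(triisopropylsilyloxy)benzofuran-2-yl]-2-[3-methoxy-4-(4-methoxybenzyloxy)benzyl]-5-oxopentyl acetate
Product: 23 (2R)-4-[6-acetyl-5-(triisopropylsilyloxy)benzofuran-2-yl]-2-(4-hydroxy-3-methoxybenzyl)-5-oxopentyl acetate (C4 epimers)
Conditions: TFA (10 vol%), anisole (10 equiv), CH2Cl2, 0 °C
Reagents that add atoms: none
Why: Acidolysis of the aryl PMB ether (SN1, cation trapped by anisole) should free the guaiacol while the aryl TIPS ether, acetate, ketone and aldehyde survive brief exposure to cold TFA.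

Step 15
Reactants: 23 (2R)-4-[6-acetyl-5-(triisopropylsilyloxy)benzofuran-2-yl]-2-(4-hydroxy-3-methoxybenzyl)-5-oxopentyl acetate
Product: 25 [(2R,3S)-5-[6-acetyl-5-(triisopropylsilyloxy)benzofuran-2-yl]-2-(4-hydroxy-3-methoxyphenyl)-3,4-dihydro-2H-pyran-3-yl]methyl acetate, via p-quinone methide 24 (not isolated)
Conditions: Ag2O (1.2 equiv), 4 Å MS, CH2Cl2 (0.005 M), rt, dark, Ar
Reagents that add atoms: none
Why: Proposed new method: Ag2O removes two electrons and two protons from the free 4-alkylguaiacol (the only unprotected phenol) to give p-quinone methide 24, whose exocyclic methide carbon is the future C2; the enol of the α-benzofuranyl aldehyde, favoured by conjugation with the heteroarene, adds to that carbon through oxygen and the guaiacol rearomatises. The closest known reaction type is the Ag2O- or DDQ-mediated conversion of 4-alkyl-2-methoxyphenols into p-quinone methides with intramolecular oxa-1,6-addition of alcohols, carboxylic acids or 1,3-dicarbonyl enols; an aldehyde enol as the oxygen nucleophile is the untested element. The dihydropyran closes in the 6-exo-trig mode on the exocyclic C=C of the methide, and O-attack is preferred because C-attack of the enol would give a cyclobutane. C2 is controlled by the C3 stereocentre: a chair-like transition state with the acetoxymethyl group and the quinoid ring pseudo-equatorial leads to the 2,3-trans ether, and since the product is a p-hydroxybenzyl enol ether that can reopen to 24, any cis isomer should drain to the trans-diequatorial half-chair. Both aldehyde epimers converge because the shared enol makes C5 sp2. The step needs oxidation at the guaiacol only (secured by the TIPS ether on the benzofuran phenol and by a small excess of oxidant at high dilution, which also restrains phenoxyl coupling and further oxidation of the product) and ring closure faster than tautomerisation of 24 to the 4-vinylphenol, which would erase C3 (secured by the tethered nucleophile and the absence of added base).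

Step 16
Reactants: 25 [(2R,3S)-5-[6-acetyl-5-(triisopropylsilyloxy)benzofuran-2-yl]-2-(4-hydroxy-3-methoxyphenyl)-3,4-dihydro-2H-pyran-3-yl]methyl acetate
Product: 26 propolis-benzofuran A
Conditions: TBAF, AcOH (1:1.2), THF, 0 °C
Reagents that add atoms: none
Why: Fluoride cleaves the aryl Si–O bond (the ortho-acetyl phenoxide is a good leaving group) and the acetic acid buffer keeps the medium non-basic, so the acetate, the enol ether and the p-hydroxybenzyl ether at C2 should be untouched.

**Compound list**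

1 | dihydroferulic acid, 3-(4-hydroxy-3-methoxyphenyl)propanoic acid | COc1cc(CCC(=O)O)ccc1O | starting material
2 | 4-methoxybenzyl 3-[3-methoxy-4-(4-methoxybenzyloxy)phenyl]propanoate | COc1cc(CCC(=O)OCc2ccc(OC)cc2)ccc1OCc1ccc(OC)cc1 | intermediate (not isolated)
3 | 3-[3-methoxy-4-(4-methoxybenzyloxy)phenyl]propanoic acid | COc1cc(CCC(=O)O)ccc1OCc1ccc(OC)cc1 | intermediate
4 | (R)-4-benzyl-2-oxazolidinone | O=C1N[C@H](Cc2ccccc2)CO1 | starting material
5 | 3-[3-methoxy-4-(4-methoxybenzyloxy)phenyl]propanoic pivalic anhydride | COc1cc(CCC(=O)OC(=O)C(C)(C)C)ccc1OCc1ccc(OC)cc1 | intermediate (not isolated)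
6 | (R)-4-benzyl-3-{3-[3-methoxy-4-(4-methoxybenzyloxy)phenyl]propanoyl}oxazolidin-2-one | COc1cc(CCC(=O)N2[C@H](Cc3ccccc3)COC2=O)ccc1OCc1ccc(OC)cc1 | intermediate
7 | 2,3-dibromopropene | C=C(Br)CBr | starting material
8 | (R)-4-benzyl-3-{(S)-4-bromo-2-[3-methoxy-4-(4-methoxybenzyloxy)benzyl]pent-4-enoyl}oxazolidin-2-one | COc1cc(C[C@@H](CC(Br)=C)C(=O)N2[C@H](Cc3ccccc3)COC2=O)ccc1OCc1ccc(OC)cc1 | intermediate
9 | (S)-4-bromo-2-[3-methoxy-4-(4-methoxybenzyloxy)benzyl]pent-4-en-1-ol | COc1cc(C[C@@H](CC(Br)=C)CO)ccc1OCc1ccc(OC)cc1 | intermediate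
10 | (S)-4-bromo-2-[3-methoxy-4-(4-methoxybenzyloxy)benzyl]pent-4-en-1-yl acetate | COc1cc(C[C@@H](CC(Br)=C)COC(C)=O)ccc1OCc1ccc(OC)cc1 | intermediate
11 | 2',5'-dimethoxyacetophenone | CC(=O)c1cc(OC)ccc1OC | starting material
12 | 1-(4-iodo-2,5-dimethoxyphenyl)ethanone | CC(=O)c1cc(OC)c(I)cc1OC | intermediate
13 | 1-(2,5-dihydroxy-4-iodophenyl)ethanone | CC(=O)c1cc(O)c(I)cc1O | intermediate
14 | (trimethylsilyl)acetylene | C#C[Si](C)(C)C | starting material
15 | 1-{2,5-dihydroxy-4-[(trimethylsilyl)ethynyl]phenyl}ethanone | CC(=O)c1cc(O)c(C#C[Si](C)(C)C)cc1O | intermediate (not isolated)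
16 | 1-(4-ethynyl-2,5-dihydroxyphenyl)ethanone | CC(=O)c1cc(O)c(C#C)cc1O | intermediate (not isolated)
17 | 1-(5-hydroxybenzofuran-6-yl)ethanone (6-acetyl-5-hydroxybenzofuran) | CC(=O)c1cc2occc2cc1O | intermediate
18 | 1-[5-(triisopropylsilyloxy)benzofuran-6-yl]ethanone | CC(=O)c1cc2occc2cc1O[Si](C(C)C)(C(C)C)C(C)C | intermediate
19 | 1-[2-(4,4,5,5-tetramethyl-1,3,2-dioxaborolan-2-yl)-5-(triisopropylsilyloxy)benzofuran-6-yl]ethanone | CC(=O)c1cc2oc(B3OC(C)(C)C(C)(C)O3)cc2cc1O[Si](C(C)C)(C(C)C)C(C)C | intermediate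
20 | (S)-4-[6-acetyl-5-(triisopropylsilyloxy)benzofuran-2-yl]-2-[3-methoxy-4-(4-methoxybenzyloxy)benzyl]pent-4-en-1-yl acetate | COc1cc(C[C@@H](CC(=C)c2cc3cc(O[Si](C(C)C)(C(C)C)C(C)C)c(C(C)=O)cc3o2)COC(C)=O)ccc1OCc1ccc(OC)cc1 | intermediate
21 | (2R)-5-hydroxy-4-[6-(1-hydroxyethyl)-5-(triisopropylsilyloxy)benzofuran-2-yl]-2-[3-methoxy-4-(4-methoxybenzyloxy)benzyl]pentyl acetate (mixture at C4 and at the carbinol carbon) | COc1cc(C[C@@H](CC(CO)c2cc3cc(O[Si](C(C)C)(C(C)C)C(C)C)c(C(C)O)cc3o2)COC(C)=O)ccc1OCc1ccc(OC)cc1 | intermediate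
22 | (2R)-4-[6-acetyl-5-(triisopropylsilyloxy)benzofuran-2-yl]-2-[3-methoxy-4-(4-methoxybenzyloxy)benzyl]-5-oxopentyl acetate (C4 epimers) | COc1cc(C[C@@H](CC(C=O)c2cc3cc(O[Si](C(C)C)(C(C)C)C(C)C)c(C(C)=O)cc3o2)COC(C)=O)ccc1OCc1ccc(OC)cc1 | intermediate
23 | (2R)-4-[6-acetyl-5-(triisopropylsilyloxy)benzofuran-2-yl]-2-(4-hydroxy-3-methoxybenzyl)-5-oxopentyl acetate (C4 epimers) | COc1cc(C[C@@H](CC(C=O)c2cc3cc(O[Si](C(C)C)(C(C)C)C(C)C)c(C(C)=O)cc3o2)COC(C)=O)ccc1O | intermediate (key-step precursor)
24 | (2R)-4-[6-acetyl-5-(triisopropylsilyloxy)benzofuran-2-yl]-2-[(3-methoxy-4-oxocyclohexa-2,5-dien-1-ylidene)methyl]-5-oxopentyl acetate (p-quinone methide) | COC1=CC(=C[C@@H](CC(C=O)c2cc3cc(O[Si](C(C)C)(C(C)C)C(C)C)c(C(C)=O)cc3o2)COC(C)=O)C=CC1=O | intermediate (not isolated)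
25 | [(2R,3S)-5-[6-acetyl-5-(triisopropylsilyloxy)benzofuran-2-yl]-2-(4-hydroxy-3-methoxyphenyl)-3,4-dihydro-2H-pyran-3-yl]methyl acetate | COc1cc([C@@H]2OC=C(c3cc4cc(O[Si](C(C)C)(C(C)C)C(C)C)c(C(C)=O)cc4o3)C[C@H]2COC(C)=O)ccc1O | intermediate (key-step product)
26 | propolis-benzofuran A, [(2R,3S)-5-(6-acetyl-5-hydroxybenzofuran-2-yl)-2-(4-hydroxy-3-methoxyphenyl)-3,4-dihydro-2H-pyran-3-yl]methyl acetate | COc1cc([C@@H]2OC=C(c3cc4cc(O)c(C(C)=O)cc4o3)C[C@H]2COC(C)=O)ccc1O | target

**Count**

Total steps: 16. Longest linear sequence: 11 steps (steps 1–5 and 11–16; the benzofuran branch, steps 6–10 and 11–16, is equally long).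

**Steps most likely to fail**

Step 15 (Proposed new method). What may go wrong: the phenoxyl radical couples through the free ortho position of the guaiacol instead of going on to the quinone methide; the quinone methide tautomerises to the 4-vinylphenol so that C3 is lost; or the product, itself a 4-alkylguaiacol, is oxidised further.

Fallback (redox-neutral, known reactions): the benzylic oxygen at C2 is brought in by an Evans syn-aldol and the ring is closed by lactol dehydration. It sets out from 4 and comes back to the route at 25.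
- N-Acylation of 4 with purchased 4-bromopent-4-enoic acid (PivCl, Et3N, LiCl) should give (R)-4-benzyl-3-(4-bromopent-4-enoyl)oxazolidin-2-one F1.
- A dibutylboron triflate/i-Pr2NEt aldol reaction with 3-methoxy-4-(4-methoxybenzyloxy)benzaldehyde should give the syn-aldol adduct F2. The (Z)-boron enolate and the (R)-auxiliary set both centres as the 2,3-trans ring requires.
- TESOTf/2,6-lutidine should give the triethylsilyl ether F3.
- LiBH4 should give the primary alcohol F4.
- Ac2O/pyridine should give the acetate F5.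
- Suzuki coupling with 19 under the conditions of step 11 should give the alkene F6.
- 9-BBN followed by NaBO3 should give the diol F7.
- Dess–Martin oxidation should give the keto-aldehyde F8.
- TFA/anisole at 0 °C should remove the PMB and TES groups, and the freed benzylic hydroxyl should close onto the aldehyde to give the lactol F9.
- PPTS in warm toluene over molecular sieves should dehydrate F9 to 25, after which step 16 follows.

Step 12. What may go wrong: hydroboration of the heteroarene-conjugated alkene is slow or places boron partly at the benzylic carbon, and the oxidative work-up hydrolyses the acetate or the aryl silyl ether.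

Fallback (no hydride, no re-oxidation): it sets out from 20 and comes back at 22, so that step 13 is not needed. Upjohn dihydroxylation of the exocyclic alkene (OsO4 cat., NMO, acetone/H2O) should give the 1,2-diol F10. Mild acid (PPTS, toluene, 60 °C) should ionise the tertiary carbinol next to the benzofuran, and a 1,2-hydride shift (pinacol-type rearrangement of a 2-aryl-1,2-diol) should give aldehyde 22 with the acetyl group untouched.

Step 11. What may go wrong: protodeboronation of the 2-benzofuranyl boronate faster than transmetallation, or hydrolysis of the acetate or the aryl silyl ether by the aqueous base.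

Fallback (the furan ring is built onto the side chain instead of being coupled to it): it sets out from 10 and 13 and comes back at 20.
- Sonogashira coupling of 10 with 14 (Pd(PPh3)2Cl2, CuI, i-Pr2NH) should give the silyl enyne F11.
- Buffered TBAF/AcOH should give the terminal enyne F12.
- Sonogashira coupling of F12 with iodophenol 13 (Pd(PPh3)2Cl2, CuI, Et3N, DMF, 60 °C) should give the o-alkynylphenol F13, which should cyclise in the same flask (5-endo-dig) to the benzofuranol F14.
- TIPSCl/imidazole should then give 20.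

**Further compounds**

F1 | step 15 | (R)-4-benzyl-3-(4-bromopent-4-enoyl)oxazolidin-2-one | C=C(Br)CCC(=O)N1[C@H](Cc2ccccc2)COC1=O
F2 | step 15 | (R)-4-benzyl-3-[(2R)-4-bromo-2-{(R)-hydroxy[3-methoxy-4-(4-methoxybenzyloxy)phenyl]methyl}pent-4-enoyl]oxazolidin-2-one (syn-aldol adduct) | COc1cc([C@H](O)[C@@H](CC(Br)=C)C(=O)N2[C@H](Cc3ccccc3)COC2=O)ccc1OCc1ccc(OC)cc1
F3 | step 15 | (R)-4-benzyl-3-[(2R)-4-bromo-2-{(R)-[3-methoxy-4-(4-methoxybenzyloxy)phenyl](triethylsilyloxy)methyl}pent-4-enoyl]oxazolidin-2-one | COc1cc([C@H](O[Si](CC)(CC)CC)[C@@H](CC(Br)=C)C(=O)N2[C@H](Cc3ccccc3)COC2=O)ccc1OCc1ccc(OC)cc1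
F4 | step 15 | (S)-4-bromo-2-{(R)-[3-methoxy-4-(4-methoxybenzyloxy)phenyl](triethylsilyloxy)methyl}pent-4-en-1-ol | COc1cc([C@H](O[Si](CC)(CC)CC)[C@@H](CC(Br)=C)CO)ccc1OCc1ccc(OC)cc1
F5 | step 15 | (S)-4-bromo-2-{(R)-[3-methoxy-4-(4-methoxybenzyloxy)phenyl](triethylsilyloxy)methyl}pent-4-en-1-yl acetate | COc1cc([C@H](O[Si](CC)(CC)CC)[C@@H](CC(Br)=C)COC(C)=O)ccc1OCc1ccc(OC)cc1
F6 | step 15 | (S)-4-[6-acetyl-5-(triisopropylsilyloxy)benzofuran-2-yl]-2-{(R)-[3-methoxy-4-(4-methoxybenzyloxy)phenyl](triethylsilyloxy)methyl}pent-4-en-1-yl acetate | COc1cc([C@H](O[Si](CC)(CC)CC)[C@@H](CC(=C)c2cc3cc(O[Si](C(C)C)(C(C)C)C(C)C)c(C(C)=O)cc3o2)COC(C)=O)ccc1OCc1ccc(OC)cc1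
F7 | step 15 | (2S)-5-hydroxy-4-[6-(1-hydroxyethyl)-5-(triisopropylsilyloxy)benzofuran-2-yl]-2-{(R)-[3-methoxy-4-(4-methoxybenzyloxy)phenyl](triethylsilyloxy)methyl}pentyl acetate (mixture at C4 and at the carbinol carbon) | COc1cc([C@H](O[Si](CC)(CC)CC)[C@@H](CC(CO)c2cc3cc(O[Si](C(C)C)(C(C)C)C(C)C)c(C(C)O)cc3o2)COC(C)=O)ccc1OCc1ccc(OC)cc1
F8 | step 15 | (2S)-4-[6-acetyl-5-(triisopropylsilyloxy)benzofuran-2-yl]-2-{(R)-[3-methoxy-4-(4-methoxybenzyloxy)phenyl](triethylsilyloxy)methyl}-5-oxopentyl acetate (C4 epimers) | COc1cc([C@H](O[Si](CC)(CC)CC)[C@@H](CC(C=O)c2cc3cc(O[Si](C(C)C)(C(C)C)C(C)C)c(C(C)=O)cc3o2)COC(C)=O)ccc1OCc1ccc(OC)cc1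
F9 | step 15 | [(2R,3S)-5-[6-acetyl-5-(triisopropylsilyloxy)benzofuran-2-yl]-6-hydroxy-2-(4-hydroxy-3-methoxyphenyl)tetrahydro-2H-pyran-3-yl]methyl acetate (lactol, mixture at C5 and C6) | COc1cc([C@@H]2OC(O)C(c3cc4cc(O[Si](C(C)C)(C(C)C)C(C)C)c(C(C)=O)cc4o3)C[C@H]2COC(C)=O)ccc1O
F10 | step 12 | (2S)-4-[6-acetyl-5-(triisopropylsilyloxy)benzofuran-2-yl]-4,5-dihydroxy-2-[3-methoxy-4-(4-methoxybenzyloxy)benzyl]pentyl acetate (C4 epimers) | COc1cc(C[C@@H](CC(O)(CO)c2cc3cc(O[Si](C(C)C)(C(C)C)C(C)C)c(C(C)=O)cc3o2)COC(C)=O)ccc1OCc1ccc(OC)cc1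
F11 | step 11 | (S)-2-[3-methoxy-4-(4-methoxybenzyloxy)benzyl]-4-methylidene-6-(trimethylsilyl)hex-5-yn-1-yl acetate | COc1cc(C[C@@H](CC(=C)C#C[Si](C)(C)C)COC(C)=O)ccc1OCc1ccc(OC)cc1
F12 | step 11 | (S)-2-[3-methoxy-4-(4-methoxybenzyloxy)benzyl]-4-methylidenehex-5-yn-1-yl acetate | COc1cc(C[C@@H](CC(=C)C#C)COC(C)=O)ccc1OCc1ccc(OC)cc1
F13 | step 11 | (S)-6-(4-acetyl-2,5-dihydroxyphenyl)-2-[3-methoxy-4-(4-methoxybenzyloxy)benzyl]-4-methylidenehex-5-yn-1-yl acetate | COc1cc(C[C@@H](CC(=C)C#Cc2cc(O)c(C(C)=O)cc2O)COC(C)=O)ccc1OCc1ccc(OC)cc1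
F14 | step 11 | (S)-4-(6-acetyl-5-hydroxybenzofuran-2-yl)-2-[3-methoxy-4-(4-methoxybenzyloxy)benzyl]pent-4-en-1-yl acetate | COc1cc(C[C@@H](CC(=C)c2cc3cc(O)c(C(C)=O)cc3o2)COC(C)=O)ccc1OCc1ccc(OC)cc1
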